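The earlier runs and the new flask are simulated for an exercise; scatter was added.

**Two stalls.** Alder kept more of its electrophile than cedar did, 52.0% against 39.6% of the charge at 40.0 h, so I looked for a number that gives such a level.

| setting | cedar | alder | flask |
|---|---|---|---|
| electrophile | 14 mM | 22 mM | 10 mM |
| nucleophile | 15 mM | 15 mM | 15.0 mM |
| gas | 0.81 mM (held) | 0.81 mM (held) | 0.81 mM (held) |
| remark | run made earlier | run made earlier |  |
| time |  |  | 40 h |

| run | time / h | electrophile / % | target / % |
|---|---|---|---|
| cedar | 2.50 | 66.0 | 34.1 |
| cedar | 8.00 | 51.9 | 47.9 |
| cedar | 15.0 | 42.3 | 57.1 |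
| cedar | 20.0 | 41.6 | 60.1 |
| cedar | 30.0 | 40.1 | 59.9 |
| cedar | 40.0 | 39.6 | 61.7 |
| alder | 2.50 | 72.0 | 28.8 |
| alder | 8.00 | 61.3 | 39.0 |
| alder | 15.0 | 54.4 | 45.9 |
| alder | 20.0 | 53.2 | 47.5 |
| alder | 30.0 | 52.7 | 47.6 |
| alder | 40.0 | 52.0 | 47.1 |

(readings scatter by 0.5 percentage points)

- part of the electrophile that has reacted at 40 h
- share of the unused nucleophile that is free and not bound as protonated nucleophile, at 40 h

**Loss number.** I let nucleophile go two ways: one per electrophile reacted, and a loss to self-condensation product whose rate, against the first, follows nucleophile over electrophile. I integrated that ratio from the charge down to zero nucleophile and kept two terms: equivalents of nucleophile equal L plus 0.5 w L squared, where L is the natural logarithm of electrophile charged over electrophile left at the level. The readings give w as 0.338 for cedar and 0.130 for alder. This loss number is twice the excess of equivalents over L, divided by L squared.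

**The curve.** The readings of cedar's electrophile fell by 34.0% of its charge in the first 2.50 h, 24 percentage points more by 15.0 h, then 2.7 points by 40.0 h. The flask, at 1.50 equivalents, stands nearer cedar than alder, so I solved for L with cedar's w. I drew a steep start, a knee near 15.0 h, and a level at 71.1% reacted. The runs do not show the bound nucleophile, so I left that open.

**The forecast.** It gave 74% reacted, above my level, and 10% free, holding the nucleophile “mostly tied up as protonated nucleophile by the acid released”.

**The result.**

    gas ⇌ free base, rate k1*(csat - [free base]) (kL = 0.0130 min⁻¹)
    acid set free + free base ⇌ salt of the base, settled at all times (K = 9.80 × 10⁷ M⁻¹)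
    electrophile + nucleophile → acid set free + target (k = 0.460 M⁻¹ min⁻¹)
    nucleophile + acid set free ⇌ protonated nucleophile, settled at all times (K = 850 M⁻¹)
    2 nucleophile → self-condensation product (k = 0.400 M⁻¹ min⁻¹)
    free base → decomposition product (k = 6.70 × 10⁻⁶ min⁻¹)

The flask gave 67.9% reacted and >99.9% of the unused nucleophile free, with nucleophile, the limiting reagent, down to 0.32% of its charge at 40.0 h while 32% of the electrophile charged stood unreacted. At 6.02 h the step to target used nucleophile 1.5 times as fast as self-condensation did. The flask's result gives w as 0.559, above cedar's 0.338. Alder's 0.130, applied to the neighbour charged with 25 mM of electrophile, gives 43.9% reacted, and that neighbour gave 44.0%.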